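A direct plan would start from the ring B enone (S)-4-(tert-butyldimethylsilyloxy)-2-methylcyclohex-2-en-1-one A1, fuse ring A onto A1 in one flask by isobutyrate enolate addition, Michael addition to methyl acrylate and Dieckmann closure to give the keto ester A2, then finish ring B and attach the coumarin to reach the keto ester A3 before the ester is removed.
Drimane numbers are used throughout: ring A is C1–C5 with C10, ring B is C5–C10, C11 stands on C9 and C12 on C8.
Its weakest steps would be these.
(a) The one-flask annulation of A1 to A2: C5 and C10 would both rest on induction from the single C6 silyloxy group of A1 while a fully substituted enolate has to attack the β-carbon next to it; 1,2-addition, enolate equilibration and closure at the wrong carbonyl stay open, so two stereocentres and a ring closure would be left to chance.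
(b) The eight steps from A2 to A3 (enol protection, C8 methylation, enol silylation, dehydrogenation with stoichiometric Pd(OAc)2, methylenation, diene hydroboration, etherification, deprotection): they would add two carbons and one stereocentre, around an ester that is only a handle.
(c) The decarbomethoxylation of A3 (LiCl, wet DMSO, 140 °C): it would be run three steps from the end on material that carries the coumarin lactone and an allylic silyl ether.

Plan of the new route
The retrosynthesis cuts the C11–O aryl ether, then C6–O and C5–H together (syn hydroboration of a C5=C6 alkene), then the C9–C10 bond.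
The enabling feature is the cis pair 5α-H/6α-O on ring B next to the C7=C8 alkene: it is the footprint of a drima-5,7-diene, so the C6 oxygen can first be the ring oxygen of a δ-lactone O–C11(=O)–C9–C8–C7–C6 hung on ring A, in whose ketene acetal the atoms C9=C11–O–C6–C5=C10 form a Claisen array.
Ring A comes first, ready-made from 2,2-dimethylcyclohexane-1,3-dione; ring B is closed second by the lactone Ireland–Claisen step, which forms C9–C10, creates the quaternary C10 and passes the reagent-set C6 configuration on to it.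
The oxygen borrowed from C6 is returned by α-face hydroboration; C9 is set by a kinetic protonation anti to the C10 methyl group.
Nothing is annulated onto a chiral enone, every carbon brought in stays in the target (no handle ester, no decarboxylation, no late dehydrogenation), and the coumarin enters three mild steps from the end.

Key step: step 7

Assumption: the 2-methylallylborane made from (−)-Ipc2BOMe should add to aldehyde 7 with the facial sense of the parent allyl reagent (Si face), which corresponds to the (S)-carbinol.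
Remark: "3,3-(ethylenedioxy)" means the 1,3-dioxolane spiro-fused at C3; the C10 methyl group is β in all bicyclic compounds.

Step 1
Reactants: 1 2,2-dimethylcyclohexane-1,3-dione
Product: 2 6,6-dimethyl-1,4-dioxaspiro[4.5]decan-7-one
Conditions: HOCH2CH2OH (1.1 equiv), p-TsOH·H2O (cat.), benzene, reflux, Dean–Stark
Reagents that add atoms: ethylene glycol OCCO
Why: Acid-catalysed ketalisation should stop at the monoketal because the second carbonyl is then flanked by the quaternary carbon and the dioxolane; it masks the future C3 ketone and creates no stereocentre.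

Step 2
Reactants: 2 6,6-dimethyl-1,4-dioxaspiro[4.5]decan-7-one
Product: 4 6,6,8-trimethyl-1,4-dioxaspiro[4.5]decan-7-one (racemic), via lithium enolate 3 (not isolated)
Conditions: LiN(i-Pr)2 (1.05 equiv), THF, −78 °C; MeI, −78 → 0 °C
Reagents that add atoms: iodomethane CI
Why: Enolate alkylation, in which the ketone can enolise only toward its single CH2 group (the future C10); the stereocentre formed is removed again in step 3.

Step 3
Reactants: 4 6,6,8-trimethyl-1,4-dioxaspiro[4.5]decan-7-one
Product: 6 6,6,8-trimethyl-1,4-dioxaspiro[4.5]dec-7-en-7-yl trifluoromethanesulfonate, via potassium enolate 5 (not isolated)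
Conditions: KN(SiMe3)2 (1.2 equiv), THF, −78 → 0 °C; PhNTf2, −78 °C → rt
Reagents that add atoms: N-phenylbis(trifluoromethanesulfonimide) O=S(=O)(N(c1ccccc1)S(=O)(=O)C(F)(F)F)C(F)(F)F
Why: O-triflation of the only possible enolate should give the tetrasubstituted enol triflate and so fix the C5=C10 double bond of ring A.

Step 4
Reactants: 6 6,6,8-trimethyl-1,4-dioxaspiro[4.5]dec-7-en-7-yl trifluoromethanesulfonate
Product: 7 6,6,8-trimethyl-1,4-dioxaspiro[4.5]dec-7-ene-7-carbaldehyde
Conditions: Pd(OAc)2 (5 mol %), 1,3-bis(diphenylphosphino)propane, CO (1 atm), Et3SiH, Et3N, DMF, 70 °C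
Reagents that add atoms: carbon monoxide [C-]#[O+]
Why: Palladium-catalysed reductive carbonylation (formylation) of an enol triflate: oxidative addition to zerovalent palladium, CO insertion and hydride transfer from the silane should install C6 as the aldehyde.

Step 5
Reactants: 7 6,6,8-trimethyl-1,4-dioxaspiro[4.5]dec-7-ene-7-carbaldehyde; 8 2-methylallylmagnesium chloride
Product: 10 (S)-3-methyl-1-(6,6,8-trimethyl-1,4-dioxaspiro[4.5]dec-7-en-7-yl)but-3-en-1-ol, via diisopinocampheylborinate 9 (not isolated)
Conditions: (−)-Ipc2BOMe, 8, Et2O, −78 °C → rt; 7, −78 °C → rt; 3 M NaOH, 30% H2O2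
Reagents that add atoms: none
Why: Brown allylboration, in which the 2-methylallyl group is delivered through a chair six-membered transition state whose face is fixed by the isopinocampheyl groups, should give the (S)-carbinol at C6, the stereocentre that later controls C10.

Step 6
Reactants: 10 (S)-3-methyl-1-(6,6,8-trimethyl-1,4-dioxaspiro[4.5]dec-7-en-7-yl)but-3-en-1-ol
Product: 13 (S)-4-methylene-6-(6,6,8-trimethyl-1,4-dioxaspiro[4.5]dec-7-en-7-yl)tetrahydro-2H-pyran-2-one, via dilithio derivative 11 (not isolated), via hydroxy acid 12 (not isolated)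
Conditions: n-BuLi (2.5 equiv), Me2NCH2CH2NMe2, Et2O/hexane, 0 °C → rt; CO2, −78 °C; cold 0.5 M HCl to pH 3; crude 12, pyridinium p-toluenesulfonate (cat.), CH2Cl2, rt
Reagents that add atoms: carbon dioxide O=C=O
Why: Alkoxide-directed allylic lithiation of the 2-methylallyl unit (dianion of a 3-methylbut-3-en-1-ol) and carboxylation at the symmetrical allyl terminus should add C11, and the δ-hydroxy acid should lactonise under mild acid without moving the exocyclic alkene; C6 is untouched.

Step 7
Reactants: 13 (S)-4-methylene-6-(6,6,8-trimethyl-1,4-dioxaspiro[4.5]dec-7-en-7-yl)tetrahydro-2H-pyran-2-one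
Product: 16 3,3-(ethylenedioxy)-9-epi-drima-5,8(12)-dien-11-oic acid (9β-H), via silyl ketene acetal 14 (not isolated), via silyl ester 15 (not isolated)
Conditions: LiN(i-Pr)2 (1.2 equiv), Me3SiCl–Et3N (3 equiv), THF, −78 °C, 13 added last; −78 °C → rt; toluene, 110 °C (sealed tube); aq NaH2PO4/THF, rt
Reagents that add atoms: none
Why: Deprotonation at C9 and O-silylation should give ketene acetal 14 (because the C8 alkene is exocyclic, the enolate has no vinylogous path to expel the C6 oxygen), and its atoms C9=C11–O–C6–C5=C10 then undergo a [3,3]-sigmatropic Ireland–Claisen shift. The closest known reaction type is the Claisen rearrangement of lactone silyl ketene acetals that carry an alkenyl group on the carbinol carbon, which gives cycloalkenecarboxylic acids and has close precedent for making a ring-fusion quaternary carbon from a 2,6,6-trimethylcyclohexenyl group. Ring B closes through the C9–C10 bond as the C6–O bond breaks; the C7–C8 link between C6 and C9 forces a boat, bicyclo[2.2.2]octene-like transition state, and the alkene emerges as C5=C6 inside the new ring. C10 is controlled by C6, since the new bond forms on the alkene face from which the oxygen leaves, so the (S)-lactone should give the 10β-methyl configuration with full chirality transfer. C9 follows from the boat geometry, which places the carboxyl group cis to C1 and trans to the C10 methyl group (9-epi); step 8 corrects this. The step needs rearrangement to outrun decomposition of 14, which the base-buffered, non-ionic conditions and the irreversible formation of the silyl ester should secure.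

Step 8
Reactants: 16 3,3-(ethylenedioxy)-9-epi-drima-5,8(12)-dien-11-oic acid (9β-H)
Product: 18 3,3-(ethylenedioxy)drima-5,8(12)-dien-11-oic acid (9α-H), via dilithium dienediolate 17 (not isolated)
Conditions: LiN(i-Pr)2 (2.5 equiv), THF, −78 → 0 °C; −78 °C, AcOH (excess) in THF
Reagents that add atoms: none
Why: Kinetic α-protonation of a carboxylic acid dianion (dienediolate): the proton should enter C9 from the α-face, anti to the axial C10 methyl group that stands perpendicular to the enolate plane, giving 9α-H (C11 β) and leaving the exocyclic alkene in place.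

Step 9
Reactants: 18 3,3-(ethylenedioxy)drima-5,8(12)-dien-11-oic acid (9α-H)
Product: 19 3,3-(ethylenedioxy)drima-5,8(12)-dien-11-ol (9α-H)
Conditions: LiAlH4, THF, 0 °C → rt
Reagents that add atoms: none
Why: Hydride reduction of the carboxylic acid to the primary alcohol, which also removes the acidity of C9–H before the next basic step; no stereocentre is touched.

Step 10
Reactants: 19 3,3-(ethylenedioxy)drima-5,8(12)-dien-11-ol (9α-H)
Product: 20 3,3-(ethylenedioxy)drima-5,7-dien-11-ol (9α-H)
Conditions: KOt-Bu (2.5 equiv), DMSO, rt, short reaction time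
Reagents that add atoms: none
Why: Base-mediated isomerisation of a skipped diene: deprotonation of the doubly allylic C7 methylene and reprotonation at C12 should give the conjugated endocyclic 5,7-diene as the more substituted isomer, while the tertiary C9–H next to the alkoxide should not be removed in the time needed.

Step 11
Reactants: 20 3,3-(ethylenedioxy)drima-5,7-dien-11-ol (9α-H)
Product: 22 3,3-(ethylenedioxy)-5α-drim-7-ene-6α,11-diol, via 6α-boryl adduct 21 (not isolated)
Conditions: BH3·THF (3 equiv), THF, 0 °C → rt; 3 M NaOH, 30% H2O2, 0 °C → rt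
Reagents that add atoms: hydrogen peroxide OO
Why: Hydroboration–oxidation of a homoannular 5,7-diene, as practised on steroidal 5,7-dienes: boron should add to C6 and hydrogen to C5 in a syn fashion from the α-face opposite the C10 and 4β methyl groups, setting 5α-H (trans ring fusion) and 6α-OH together, whereas attack on C7=C8 would push the C8 methyl group against the C10 methyl group or pass C11; oxidation goes with retention.

Step 12
Reactants: 22 3,3-(ethylenedioxy)-5α-drim-7-ene-6α,11-diol; 23 umbelliferone (7-hydroxy-2H-chromen-2-one)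
Product: 24 7-{[3,3-(ethylenedioxy)-6α-hydroxy-5α-drim-7-en-11-yl]oxy}-2H-chromen-2-one
Conditions: PPh3, i-PrO2CN=NCO2i-Pr, THF, 0 °C → rt
Reagents that add atoms: none
Why: Mitsunobu etherification of the primary C11 alcohol by the acidic phenol; the secondary allylic C6 alcohol, flanked by the gem-dimethyl carbon, should not compete, and no stereocentre is involved.

Step 13
Reactants: 24 7-{[3,3-(ethylenedioxy)-6α-hydroxy-5α-drim-7-en-11-yl]oxy}-2H-chromen-2-one
Product: 25 7-{[6α-acetoxy-3,3-(ethylenedioxy)-5α-drim-7-en-11-yl]oxy}-2H-chromen-2-one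
Conditions: Ac2O, pyridine, 4-(dimethylamino)pyridine (cat.), CH2Cl2, rt
Reagents that add atoms: acetic anhydride CC(=O)OC(C)=O
Why: Nucleophile-catalysed acylation of the only free hydroxyl group, with retention at C6.

Step 14
Reactants: 25 7-{[6α-acetoxy-3,3-(ethylenedioxy)-5α-drim-7-en-11-yl]oxy}-2H-chromen-2-one
Product: 26 7-[(6α-acetoxy-3-oxo-5α,9α-drim-7-en-11-yl)oxy]-2H-chromen-2-one (CNP0140705.1)
Conditions: pyridinium p-toluenesulfonate (0.3 equiv), acetone/H2O 10:1, 50 °C
Reagents that add atoms: water O
Why: Acid-catalysed hydrolysis of a dioxolane that is strained by the neighbouring gem-dimethyl group, at an acidity too low to ionise the allylic acetate or open the coumarin; C5 is not α to the new ketone, so no stereocentre is at risk.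

Compound list
1 | 2,2-dimethylcyclohexane-1,3-dione | CC1(C)C(=O)CCCC1=O | starting material
2 | 6,6-dimethyl-1,4-dioxaspiro[4.5]decan-7-one | CC1(C)C(=O)CCCC12OCCO2 | intermediate
3 | lithium enolate of 2 | [Li]OC1=CCCC2(OCCO2)C1(C)C | intermediate
4 | 6,6,8-trimethyl-1,4-dioxaspiro[4.5]decan-7-one (racemic) | CC1CCC2(OCCO2)C(C)(C)C1=O | intermediate
5 | potassium enolate of 4 | [K]OC1=C(C)CCC2(OCCO2)C1(C)C | intermediate
6 | 6,6,8-trimethyl-1,4-dioxaspiro[4.5]dec-7-en-7-yl trifluoromethanesulfonate | CC1=C(OS(=O)(=O)C(F)(F)F)C(C)(C)C2(CC1)OCCO2 | intermediate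
7 | 6,6,8-trimethyl-1,4-dioxaspiro[4.5]dec-7-ene-7-carbaldehyde | CC1=C(C=O)C(C)(C)C2(CC1)OCCO2 | intermediate
8 | 2-methylallylmagnesium chloride | C=C(C)C[Mg]Cl | starting material
9 | O-diisopinocampheylboryl derivative of 10 (borinate) | C=C(C)C[C@H](OB([C@@H]1C[C@@H]2C[C@@H](C2(C)C)[C@H]1C)[C@@H]1C[C@@H]2C[C@@H](C2(C)C)[C@H]1C)C1=C(C)CCC2(OCCO2)C1(C)C | intermediate
10 | (S)-3-methyl-1-(6,6,8-trimethyl-1,4-dioxaspiro[4.5]dec-7-en-7-yl)but-3-en-1-ol | C=C(C)C[C@H](O)C1=C(C)CCC2(OCCO2)C1(C)C | intermediate
11 | dilithio derivative of 10 (lithium alkoxide, allyllithium at the former methyl group) | [Li]CC(=C)C[C@H](O[Li])C1=C(C)CCC2(OCCO2)C1(C)C | intermediate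
12 | (S)-5-hydroxy-3-methylene-5-(6,6,8-trimethyl-1,4-dioxaspiro[4.5]dec-7-en-7-yl)pentanoic acid | OC(=O)CC(=C)C[C@H](O)C1=C(C)CCC2(OCCO2)C1(C)C | intermediate
13 | (S)-4-methylene-6-(6,6,8-trimethyl-1,4-dioxaspiro[4.5]dec-7-en-7-yl)tetrahydro-2H-pyran-2-one | O=C1CC(=C)C[C@@H](C2=C(C)CCC3(OCCO3)C2(C)C)O1 | intermediate
14 | trimethylsilyl ketene acetal of 13 | C[Si](C)(C)OC1=CC(=C)C[C@@H](C2=C(C)CCC3(OCCO3)C2(C)C)O1 | intermediate
15 | trimethylsilyl ester of 16 | C[Si](C)(C)OC(=O)[C@@H]1C(=C)CC=C2C(C)(C)C3(OCCO3)CC[C@]12C | intermediate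
16 | 3,3-(ethylenedioxy)-9-epi-drima-5,8(12)-dien-11-oic acid (9β-H; carboxyl trans to the C10 methyl group) | OC(=O)[C@@H]1C(=C)CC=C2C(C)(C)C3(OCCO3)CC[C@]12C | intermediate
17 | dilithium dienediolate of 16 | [Li]OC(O[Li])=C1C(=C)CC=C2C(C)(C)C3(OCCO3)CC[C@]12C | intermediate
18 | 3,3-(ethylenedioxy)drima-5,8(12)-dien-11-oic acid (9α-H; carboxyl cis to the C10 methyl group) | OC(=O)[C@H]1C(=C)CC=C2C(C)(C)C3(OCCO3)CC[C@]12C | intermediate
19 | 3,3-(ethylenedioxy)drima-5,8(12)-dien-11-ol (9α-H) | OC[C@H]1C(=C)CC=C2C(C)(C)C3(OCCO3)CC[C@]12C | intermediate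
20 | 3,3-(ethylenedioxy)drima-5,7-dien-11-ol (9α-H) | OC[C@H]1C(C)=CC=C2C(C)(C)C3(OCCO3)CC[C@]12C | intermediate
21 | 6α-boryl adduct of 20 (11-O-boryl) | BOC[C@H]1C(C)=C[C@H](B)[C@H]2C(C)(C)C3(OCCO3)CC[C@]12C | intermediate
22 | 3,3-(ethylenedioxy)-5α-drim-7-ene-6α,11-diol | OC[C@H]1C(C)=C[C@H](O)[C@H]2C(C)(C)C3(OCCO3)CC[C@]12C | intermediate
23 | umbelliferone (7-hydroxy-2H-chromen-2-one) | O=c1ccc2ccc(O)cc2o1 | starting material
24 | 7-{[3,3-(ethylenedioxy)-6α-hydroxy-5α-drim-7-en-11-yl]oxy}-2H-chromen-2-one | O=c1ccc2ccc(OC[C@H]3C(C)=C[C@H](O)[C@H]4C(C)(C)C5(OCCO5)CC[C@]34C)cc2o1 | intermediate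
25 | 7-{[6α-acetoxy-3,3-(ethylenedioxy)-5α-drim-7-en-11-yl]oxy}-2H-chromen-2-one | O=c1ccc2ccc(OC[C@H]3C(C)=C[C@H](OC(C)=O)[C@H]4C(C)(C)C5(OCCO5)CC[C@]34C)cc2o1 | intermediate
26 | 7-[(6α-acetoxy-3-oxo-5α,9α-drim-7-en-11-yl)oxy]-2H-chromen-2-one (CNP0140705.1) | CC(=O)O[C@H]1C=C(C)[C@H](COc2ccc3ccc(=O)oc3c2)[C@@]2(C)CCC(=O)C(C)(C)[C@H]12 | target

Total step count: 14. Longest linear sequence: 14 steps (from 1).

Steps most likely to fail

Step 7 (lactone Ireland–Claisen). What may go wrong: the silyl ketene acetal may decompose (C-silylation, loss of silicon, ionisation of the allylic C6–O bond) faster than it passes through the strained boat transition state that has to create a quaternary carbon. Fallback, from 13 back to 16: the neutral aliphatic Claisen rearrangement of the corresponding cyclic enol ether, which tolerates much higher temperatures. Lactone 13 would be reduced with i-Bu2AlH (CH2Cl2, −78 °C) to the lactol (6S)-4-methylene-6-(6,6,8-trimethyl-1,4-dioxaspiro[4.5]dec-7-en-7-yl)tetrahydro-2H-pyran-2-ol F1. MeSO2Cl/Et3N (0 → 60 °C) should dehydrate it to the dienyl ether (S)-4-methylene-2-(6,6,8-trimethyl-1,4-dioxaspiro[4.5]dec-7-en-7-yl)-3,4-dihydro-2H-pyran F2. Heating this ether (decalin, base-washed glass, about 200 °C) should lead, through the same boat array and with the same chirality transfer, to the aldehyde 3,3-(ethylenedioxy)-9-epi-drima-5,8(12)-dien-11-al F3. Oxidation with NaClO2/NaH2PO4/2-methyl-2-butene would then return to acid 16.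

Step 6 (dianion carboxylation and lactonisation). What may go wrong: lithiation at another allylic position (the ring A methyl group or C7), attack of n-BuLi on the dioxolane, or migration of the exocyclic alkene into conjugation during lactonisation. Fallback, from 7 back to 13: build the same chain by cross-coupling instead of a carbanion. Aldehyde 7 would undergo reagent-controlled 2-bromoallylboration (the 2-bromoallyl analogue of the borane of step 5, made from Ipc2BBr of the same pinene series and allene) to the alcohol (S)-3-bromo-1-(6,6,8-trimethyl-1,4-dioxaspiro[4.5]dec-7-en-7-yl)but-3-en-1-ol F4. Negishi coupling of its vinyl bromide with the Reformatsky reagent BrZnCH2CO2Et (Pd(PPh3)4, THF, 60 °C) should give the ester ethyl (S)-5-hydroxy-3-methylene-5-(6,6,8-trimethyl-1,4-dioxaspiro[4.5]dec-7-en-7-yl)pentanoate F5. This would close to lactone 13 with pyridinium p-toluenesulfonate in toluene at 60 °C.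

Step 11 (diene hydroboration). What may go wrong: poor site selectivity between the two trisubstituted alkenes of the diene (boron adding at C7=C8 or at both), or isomerisation of the allylborane before oxidation. Fallback, from 19 back to 25: hydroborate while C8 is not an alkene. Mukaiyama hydration of the exocyclic alkene of 19 (Co(acac)2, PhSiH3, O2, i-PrOH) should give the tertiary alcohol 3,3-(ethylenedioxy)drim-5-ene-8,11-diol F6. Hydroboration–oxidation of its single alkene (BH3·THF; NaOH, H2O2) should give the triol 3,3-(ethylenedioxy)-5α-drimane-6α,8,11-triol F7. Mitsunobu etherification with 23 would give the aryl ether 7-{[3,3-(ethylenedioxy)-6α,8-dihydroxy-5α-driman-11-yl]oxy}-2H-chromen-2-one F8, and acetylation of its secondary hydroxyl the acetate 7-{[6α-acetoxy-3,3-(ethylenedioxy)-8-hydroxy-5α-driman-11-yl]oxy}-2H-chromen-2-one F9. Dehydration of the tertiary alcohol toward C7 (SOCl2, pyridine, −78 → 0 °C) would return to 25.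

Further compounds
F1 | step 7 | (6S)-4-methylene-6-(6,6,8-trimethyl-1,4-dioxaspiro[4.5]dec-7-en-7-yl)tetrahydro-2H-pyran-2-ol (anomers) | OC1CC(=C)C[C@@H](C2=C(C)CCC3(OCCO3)C2(C)C)O1
F2 | step 7 | (S)-4-methylene-2-(6,6,8-trimethyl-1,4-dioxaspiro[4.5]dec-7-en-7-yl)-3,4-dihydro-2H-pyran | C=C1C[C@@H](C2=C(C)CCC3(OCCO3)C2(C)C)OC=C1
F3 | step 7 | 3,3-(ethylenedioxy)-9-epi-drima-5,8(12)-dien-11-al | O=C[C@@H]1C(=C)CC=C2C(C)(C)C3(OCCO3)CC[C@]12C
F4 | step 6 | (S)-3-bromo-1-(6,6,8-trimethyl-1,4-dioxaspiro[4.5]dec-7-en-7-yl)but-3-en-1-ol | C=C(Br)C[C@H](O)C1=C(C)CCC2(OCCO2)C1(C)C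
F5 | step 6 | ethyl (S)-5-hydroxy-3-methylene-5-(6,6,8-trimethyl-1,4-dioxaspiro[4.5]dec-7-en-7-yl)pentanoate | CCOC(=O)CC(=C)C[C@H](O)C1=C(C)CCC2(OCCO2)C1(C)C
F6 | step 11 | 3,3-(ethylenedioxy)drim-5-ene-8,11-diol (C8 epimers) | OC[C@H]1C(C)(O)CC=C2C(C)(C)C3(OCCO3)CC[C@]12C
F7 | step 11 | 3,3-(ethylenedioxy)-5α-drimane-6α,8,11-triol (C8 epimers) | OC[C@H]1C(C)(O)C[C@H](O)[C@H]2C(C)(C)C3(OCCO3)CC[C@]12C
F8 | step 11 | 7-{[3,3-(ethylenedioxy)-6α,8-dihydroxy-5α-driman-11-yl]oxy}-2H-chromen-2-one (C8 epimers) | O=c1ccc2ccc(OC[C@H]3C(C)(O)C[C@H](O)[C@H]4C(C)(C)C5(OCCO5)CC[C@]34C)cc2o1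
F9 | step 11 | 7-{[6α-acetoxy-3,3-(ethylenedioxy)-8-hydroxy-5α-driman-11-yl]oxy}-2H-chromen-2-one (C8 epimers) | O=c1ccc2ccc(OC[C@H]3C(C)(O)C[C@H](OC(C)=O)[C@H]4C(C)(C)C5(OCCO5)CC[C@]34C)cc2o1
A1 | direct plan | (S)-4-(tert-butyldimethylsilyloxy)-2-methylcyclohex-2-en-1-one | CC(C)(C)[Si](C)(C)O[C@H]1CCC(=O)C(C)=C1
A2 | direct plan | methyl 6α-(tert-butyldimethylsilyloxy)-3-hydroxy-9-oxo-11,12-dinor-5α-drim-2-ene-2-carboxylate | CC(C)(C)[Si](C)(C)O[C@H]1CCC(=O)[C@@]2(C)CC(C(=O)OC)=C(O)C(C)(C)[C@H]12
A3 | direct plan | methyl 6α-(tert-butyldimethylsilyloxy)-3-hydroxy-11-[(2-oxo-2H-chromen-7-yl)oxy]-5α,9α-drima-2,7-diene-2-carboxylate | CC(C)(C)[Si](C)(C)O[C@H]1C=C(C)[C@H](COc3ccc4ccc(=O)oc4c3)[C@@]2(C)CC(C(=O)OC)=C(O)C(C)(C)[C@H]12
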